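**Plan**

- Retrosynthetic cuts: first the six aryl methyl ethers and the C6–vinyl bond (Suzuki–Miyaura). Then, in each 2,3-diaryl-2,3-dihydrobenzofuran, the C2–C3 bond, back to a diaryl carbene at C3 and the benzylic CH2 of an aryl benzyl ether. Last, the C3–aryl bond of each carbene precursor, back to a 2,6-bis(benzyloxy)benzonitrile and an aryl-metal.
- Forward order: two nitriles are made by SNAr. The dihydrobenzofuran carrying the 2,4-dioxygenated aryl group (primed locants) is built first (steps 1–3). Its C6′ bromide is metallated and added to the second nitrile (step 5), and a second carbene C–H insertion closes the stilbene-side dihydrofuran ring (O1, C2, C3, C3a, C7a) as the last ring (step 6). Acid equilibration, Suzuki coupling and demethylation follow.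
- Enabling feature: in both benzo rings C3a lies between two oxygens (C4–O and C7a–O) on the local twofold axis through C3a and C6. A carbene on C3 therefore faces two homotopic ArCH2–O groups, and insertion into either gives the same ring. The C2 aryl groups (4-oxygenated and 2,4-dioxygenated phenyl) are exactly the aryl groups of PMB and 2,4-dimethoxybenzyl ethers and make the C–H to be inserted hydridic.
- Stereochemistry: C3′ and C3 are set by the chiral Rh(II) carboxylate in steps 3 and 6 (catalyst control). C2′ and C2 are formed cis and are equilibrated to trans in step 7 by reversible ionisation of the C2–O bonds, which leaves C3 and C3′ untouched. The E-alkene comes from the E-alkenylboronic acid.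
- Helpers: N2 (lost in the insertion) and the spare benzyl ether on each benzo ring (removed in step 7). No ring is formed after step 6.

Key step: step 6

The enantiomer of Rh2(PTAD)4 in steps 3 and 6 is chosen to deliver the (3R) series; the trial run of step 3 will show the sense of induction.

**Route**

Step 1
Reactants: 1 4-bromo-2,6-difluorobenzonitrile; 2 2,4-dimethoxybenzyl alcohol (2.2 equiv)
Product: 3 4-bromo-2,6-bis[(2,4-dimethoxybenzyl)oxy]benzonitrile
Conditions: NaH, THF, 0 °C → 60 °C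
Reagents that add atoms: none
Why: Double nucleophilic aromatic substitution (SNAr) of the two fluorides ortho to the nitrile should proceed through nitrile-stabilised Meisenheimer adducts, fluoride being displaced far faster than the para bromide, so the C–Br handle survives.

Step 2
Reactants: 4 1-bromo-3,5-dimethoxybenzene; 3 4-bromo-2,6-bis[(2,4-dimethoxybenzyl)oxy]benzonitrile
Product: 7 [4-bromo-2,6-bis[(2,4-dimethoxybenzyl)oxy]phenyl](3,5-dimethoxyphenyl)methanone hydrazone, via 3,5-dimethoxyphenylmagnesium bromide 5 (not isolated), via diaryl N-H ketimine 6 (not isolated)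
Conditions: Mg, THF, 45 °C; then 3, THF, 60 °C; MeOH, 0 °C; N2H4·H2O (10 equiv), AcOH (cat.), EtOH, 70 °C
Reagents that add atoms: hydrazine (used as the hydrate), NN
Why: Grignard addition to a nitrile stops at the N-magnesio ketimine, and the N–H ketimine released by methanol should exchange NH for N–NH2 with hydrazine (transimination) more readily than the corresponding di-ortho-substituted benzophenone would condense; the hydrazone geometry is irrelevant.

Step 3
Reactants: 7 [4-bromo-2,6-bis[(2,4-dimethoxybenzyl)oxy]phenyl](3,5-dimethoxyphenyl)methanone hydrazone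
Product: 9 (2S,3R)-6-bromo-4-[(2,4-dimethoxybenzyl)oxy]-2-(2,4-dimethoxyphenyl)-3-(3,5-dimethoxyphenyl)-2,3-dihydrobenzofuran (2,3-cis), via diaryldiazomethane 8 (not isolated)
Conditions: MnO2, CH2Cl2, 0 °C; filtration; Rh2(PTAD)4 (1 mol %; the catalyst antipode that gives the 3R series), CH2Cl2, −20 °C → rt
Reagents that add atoms: none
Why: Dehydrogenation of the hydrazone gives the diaryldiazomethane, and the derived donor/donor rhodium carbene should insert into a benzylic O–CH2 hydrogen of one of the two homotopic 2,4-dimethoxybenzyl ethers (enantioselective intramolecular C–H insertion), the chiral catalyst setting C3′ (R) and the compact insertion geometry placing the C2′ aryl group cis to it.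

Step 4
Reactants: 1 4-bromo-2,6-difluorobenzonitrile; 10 4-methoxybenzyl alcohol (2.2 equiv)
Product: 11 4-bromo-2,6-bis[(4-methoxybenzyl)oxy]benzonitrile
Conditions: NaH, THF, 0 °C → 60 °C
Reagents that add atoms: none
Why: The same double SNAr as in step 1 should give the symmetric bis-PMB ether with the bromide intact.

Step 5
Reactants: 9 (2S,3R)-6-bromo-4-[(2,4-dimethoxybenzyl)oxy]-2-(2,4-dimethoxyphenyl)-3-(3,5-dimethoxyphenyl)-2,3-dihydrobenzofuran; 11 4-bromo-2,6-bis[(4-methoxybenzyl)oxy]benzonitrile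
Product: 15 hydrazone of [4-bromo-2,6-bis[(4-methoxybenzyl)oxy]phenyl][(2S,3R)-4-[(2,4-dimethoxybenzyl)oxy]-2-(2,4-dimethoxyphenyl)-3-(3,5-dimethoxyphenyl)-2,3-dihydrobenzofuran-6-yl]methanone, via aryllithium 12 (not isolated), via arylmagnesium bromide 13 (not isolated), via diaryl N-H ketimine 14 (not isolated)
Conditions: n-BuLi, THF, −78 °C; MgBr2·OEt2, −78 → 0 °C; 11, THF, 55 °C; MeOH, 0 °C; N2H4·H2O (10 equiv), AcOH (cat.), EtOH, 70 °C
Reagents that add atoms: hydrazine (used as the hydrate), NN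
Why: Bromine–lithium exchange at −78 °C is faster than any deprotonation, transmetallation to magnesium lowers the basicity and prevents halogen scrambling with the bromide of 11, and the Grignard addition to the nitrile followed by transimination repeats the reaction types of step 2; no stereocentre is involved, and any epimerisation at C2′ would be inconsequential because step 7 equilibrates that centre.

Step 6
Reactants: 15 hydrazone of [4-bromo-2,6-bis[(4-methoxybenzyl)oxy]phenyl][(2S,3R)-4-[(2,4-dimethoxybenzyl)oxy]-2-(2,4-dimethoxyphenyl)-3-(3,5-dimethoxyphenyl)-2,3-dihydrobenzofuran-6-yl]methanone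
Product: 17 (2S,3R)-6-bromo-4-[(4-methoxybenzyl)oxy]-2-(4-methoxyphenyl)-3-[(2S,3R)-4-[(2,4-dimethoxybenzyl)oxy]-2-(2,4-dimethoxyphenyl)-3-(3,5-dimethoxyphenyl)-2,3-dihydrobenzofuran-6-yl]-2,3-dihydrobenzofuran (both rings 2,3-cis), via diaryldiazomethane 16 (not isolated)
Conditions: MnO2, CH2Cl2, 0 °C; filtration; slow addition to Rh2(PTAD)4 (2 mol %; the enantiomer that gives 3R in the new ring), CH2Cl2, −20 °C → rt
Reagents that add atoms: none
Why: MnO2 dehydrogenates the hydrazone to diaryldiazomethane 16, which the rhodium catalyst converts with loss of N2 into a donor/donor carbene centred on the future C3; the carbene inserts, in a concerted, asynchronous, hydride-transfer-like transition state, into a benzylic O–CH2 hydrogen of an ortho 4-methoxybenzyl ether and so forms the C2–C3 bond. The closest known reaction type is the Rh(II)-catalysed enantioselective intramolecular C–H insertion of diaryl carbenes derived from 2-(benzyloxy)benzophenone hydrazones, which gives cis-2,3-diaryl-2,3-dihydrobenzofurans. The dihydrofuran ring closes by 1,5-C–H insertion through a five-membered cyclic transition state, the O1–C7a, O1–C2 and C3–C3a bonds being already in place. C3 is set by the chiral carboxylate ligands of the catalyst, independently of the remote C2′ and C3′ centres, and C2 is set cis to C3 by the compact insertion transition state, a kinetic outcome that step 7 corrects. The step needs site selectivity, and ring B secures it: C3a lies between two identical O-PMB groups on the local twofold axis through C6–Br, so both candidate CH2 groups are homotopic and give the same product, while every other C–H bond is either out of geometric reach or lacks the combined activation by an oxygen lone pair and a 4-methoxyphenyl ring. Slow addition of 16 to the catalyst keeps its concentration low and should suppress azine formation.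

Step 7
Reactants: 17 the cis,cis bis(dihydrobenzofuran) from step 6
Product: 18 (2R,3R)-6-bromo-3-[(2R,3R)-2-(2,4-dimethoxyphenyl)-3-(3,5-dimethoxyphenyl)-4-hydroxy-2,3-dihydrobenzofuran-6-yl]-2-(4-methoxyphenyl)-2,3-dihydrobenzofuran-4-ol (both rings 2,3-trans)
Conditions: TFA/CH2Cl2 (1:4), pentamethylbenzene (10 equiv), 0 °C → rt
Reagents that add atoms: none
Why: Acid should ionise the C2–O and C2′–O bonds reversibly to benzylic cations stabilised by the 4-methoxyphenyl and 2,4-dimethoxyphenyl groups (acid-catalysed epimerisation of 2-aryl-2,3-dihydrobenzofurans), re-closure by either of the two equivalent ring oxygens returning the same constitution in the more stable 2,3-trans form with C3 and C3′ untouched, while the same acid cleaves the PMB and 2,4-dimethoxybenzyl aryl ethers and pentamethylbenzene traps their cations (Friedel–Crafts).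

Step 8
Reactants: 18 the trans,trans diphenol bromide from step 7; 19 (E)-2-(4-methoxyphenyl)vinylboronic acid
Product: 20 (2R,3R)-3-[(2R,3R)-2-(2,4-dimethoxyphenyl)-3-(3,5-dimethoxyphenyl)-4-hydroxy-2,3-dihydrobenzofuran-6-yl]-2-(4-methoxyphenyl)-6-[(E)-2-(4-methoxyphenyl)ethenyl]-2,3-dihydrobenzofuran-4-ol
Conditions: Pd(OAc)2 (5 mol %), SPhos (10 mol %), K3PO4, dioxane/H2O (4:1), 80 °C
Reagents that add atoms: none
Why: Suzuki–Miyaura coupling of the aryl bromide with the E-alkenylboronic acid proceeds with retention of alkene geometry and tolerates the two free phenols.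

Step 9
Reactants: 20 the hexamethyl ether from step 8
Product: 21 target CNP0118407.2: (2R,3R)-3-[(2R,3R)-2-(2,4-dihydroxyphenyl)-3-(3,5-dihydroxyphenyl)-4-hydroxy-2,3-dihydrobenzofuran-6-yl]-2-(4-hydroxyphenyl)-6-[(E)-2-(4-hydroxyphenyl)ethenyl]-2,3-dihydrobenzofuran-4-ol
Conditions: BBr3 (15 equiv), CH2Cl2, −78 °C → rt; then H2O, 0 °C
Reagents that add atoms: none
Why: Boron tribromide should cleave all six aryl methyl ethers (Lewis acid-mediated ether cleavage); both dihydrobenzofurans are already the thermodynamic trans isomers, so reversible C2–O ionisation would return the same stereoisomer, and the stilbene sits para to C3a, out of reach of the C3 aryl group, so no intramolecular cyclisation is available.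

**Compound list**

1 | 4-bromo-2,6-difluorobenzonitrile | N#Cc1c(F)cc(Br)cc1F | starting material
2 | 2,4-dimethoxybenzyl alcohol | COc1ccc(CO)c(OC)c1 | starting material
3 | 4-bromo-2,6-bis[(2,4-dimethoxybenzyl)oxy]benzonitrile | N#Cc1c(OCc2ccc(OC)cc2OC)cc(Br)cc1OCc1ccc(OC)cc1OC | intermediate
4 | 1-bromo-3,5-dimethoxybenzene | COc1cc(Br)cc(OC)c1 | starting material
5 | 3,5-dimethoxyphenylmagnesium bromide (not isolated) | COc1cc([Mg]Br)cc(OC)c1 | intermediate
6 | [4-bromo-2,6-bis[(2,4-dimethoxybenzyl)oxy]phenyl](3,5-dimethoxyphenyl)methanimine (not isolated) | N=C(c1cc(OC)cc(OC)c1)c1c(OCc2ccc(OC)cc2OC)cc(Br)cc1OCc1ccc(OC)cc1OC | intermediate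
7 | [4-bromo-2,6-bis[(2,4-dimethoxybenzyl)oxy]phenyl](3,5-dimethoxyphenyl)methanone hydrazone | NN=C(c1cc(OC)cc(OC)c1)c1c(OCc2ccc(OC)cc2OC)cc(Br)cc1OCc1ccc(OC)cc1OC | intermediate
8 | 5-bromo-2-[diazo(3,5-dimethoxyphenyl)methyl]-1,3-bis[(2,4-dimethoxybenzyl)oxy]benzene (not isolated) | [N-]=[N+]=C(c1cc(OC)cc(OC)c1)c1c(OCc2ccc(OC)cc2OC)cc(Br)cc1OCc1ccc(OC)cc1OC | intermediate
9 | (2S,3R)-6-bromo-4-[(2,4-dimethoxybenzyl)oxy]-2-(2,4-dimethoxyphenyl)-3-(3,5-dimethoxyphenyl)-2,3-dihydrobenzofuran (cis) | Brc1cc(OCc2ccc(OC)cc2OC)c2c(c1)O[C@H](c1ccc(OC)cc1OC)[C@@H]2c1cc(OC)cc(OC)c1 | intermediate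
10 | 4-methoxybenzyl alcohol | COc1ccc(CO)cc1 | starting material
11 | 4-bromo-2,6-bis[(4-methoxybenzyl)oxy]benzonitrile | N#Cc1c(OCc2ccc(OC)cc2)cc(Br)cc1OCc1ccc(OC)cc1 | intermediate
12 | 6-lithio analogue of 9 (Li in place of Br; not isolated) | [Li]c1cc(OCc2ccc(OC)cc2OC)c2c(c1)O[C@H](c1ccc(OC)cc1OC)[C@@H]2c1cc(OC)cc(OC)c1 | intermediate
13 | 6-(bromomagnesio) analogue of 9 (not isolated) | Br[Mg]c1cc(OCc2ccc(OC)cc2OC)c2c(c1)O[C@H](c1ccc(OC)cc1OC)[C@@H]2c1cc(OC)cc(OC)c1 | intermediate
14 | [4-bromo-2,6-bis[(4-methoxybenzyl)oxy]phenyl][(2S,3R)-4-[(2,4-dimethoxybenzyl)oxy]-2-(2,4-dimethoxyphenyl)-3-(3,5-dimethoxyphenyl)-2,3-dihydrobenzofuran-6-yl]methanimine (not isolated) | N=C(c1c(OCc2ccc(OC)cc2)cc(Br)cc1OCc1ccc(OC)cc1)c1cc(OCc2ccc(OC)cc2OC)c2c(c1)O[C@H](c1ccc(OC)cc1OC)[C@@H]2c1cc(OC)cc(OC)c1 | intermediate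
15 | hydrazone of the diaryl ketone corresponding to 14 | NN=C(c1c(OCc2ccc(OC)cc2)cc(Br)cc1OCc1ccc(OC)cc1)c1cc(OCc2ccc(OC)cc2OC)c2c(c1)O[C@H](c1ccc(OC)cc1OC)[C@@H]2c1cc(OC)cc(OC)c1 | intermediate
16 | diaryldiazomethane corresponding to 15 (not isolated) | [N-]=[N+]=C(c1c(OCc2ccc(OC)cc2)cc(Br)cc1OCc1ccc(OC)cc1)c1cc(OCc2ccc(OC)cc2OC)c2c(c1)O[C@H](c1ccc(OC)cc1OC)[C@@H]2c1cc(OC)cc(OC)c1 | intermediate
17 | (2S,3R)-6-bromo-4-[(4-methoxybenzyl)oxy]-2-(4-methoxyphenyl)-3-[(2S,3R)-4-[(2,4-dimethoxybenzyl)oxy]-2-(2,4-dimethoxyphenyl)-3-(3,5-dimethoxyphenyl)-2,3-dihydrobenzofuran-6-yl]-2,3-dihydrobenzofuran (both rings cis) | Brc1cc(OCc2ccc(OC)cc2)c2c(c1)O[C@H](c1ccc(OC)cc1)[C@@H]2c1cc(OCc2ccc(OC)cc2OC)c2c(c1)O[C@H](c1ccc(OC)cc1OC)[C@@H]2c1cc(OC)cc(OC)c1 | intermediate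
18 | (2R,3R)-6-bromo-3-[(2R,3R)-2-(2,4-dimethoxyphenyl)-3-(3,5-dimethoxyphenyl)-4-hydroxy-2,3-dihydrobenzofuran-6-yl]-2-(4-methoxyphenyl)-2,3-dihydrobenzofuran-4-ol (both rings trans) | Brc1cc(O)c2c(c1)O[C@@H](c1ccc(OC)cc1)[C@@H]2c1cc(O)c2c(c1)O[C@@H](c1ccc(OC)cc1OC)[C@@H]2c1cc(OC)cc(OC)c1 | intermediate
19 | (E)-2-(4-methoxyphenyl)vinylboronic acid | COc1ccc(/C=C/B(O)O)cc1 | starting material
20 | (2R,3R)-3-[(2R,3R)-2-(2,4-dimethoxyphenyl)-3-(3,5-dimethoxyphenyl)-4-hydroxy-2,3-dihydrobenzofuran-6-yl]-2-(4-methoxyphenyl)-6-[(E)-2-(4-methoxyphenyl)ethenyl]-2,3-dihydrobenzofuran-4-ol | COc1ccc(/C=C/c2cc(O)c3c(c2)O[C@@H](c2ccc(OC)cc2)[C@@H]3c2cc(O)c3c(c2)O[C@@H](c2ccc(OC)cc2OC)[C@@H]3c2cc(OC)cc(OC)c2)cc1 | intermediate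
21 | CNP0118407.2, (2R,3R)-3-[(2R,3R)-2-(2,4-dihydroxyphenyl)-3-(3,5-dihydroxyphenyl)-4-hydroxy-2,3-dihydrobenzofuran-6-yl]-2-(4-hydroxyphenyl)-6-[(E)-2-(4-hydroxyphenyl)ethenyl]-2,3-dihydrobenzofuran-4-ol | Oc1ccc(/C=C/c2cc(O)c3c(c2)O[C@@H](c2ccc(O)cc2)[C@@H]3c2cc(O)c3c(c2)O[C@@H](c2ccc(O)cc2O)[C@@H]3c2cc(O)cc(O)c2)cc1 | target

**Step count**

Total: 9 steps. Longest linear sequence: 8 steps (1, 2, 3, 5, 6, 7, 8, 9); step 4 lies on a side branch.

**Steps most likely to fail**

Step 6. The carbene is flanked by two ortho ether groups, so carbene transfer may be slow and azine formation may compete. The catalyst may also discriminate the two carbene faces poorly, which would give the C3 epimer, a diastereomer because C2′ and C3′ are already fixed. The fallback is a polar, carbene-free closure of the same ring that gives up catalyst control of C3. It sets out from ketimine 14, which is hydrolysed (AcOH, H2O, THF, 40 °C) instead of being treated with hydrazine, to give the diaryl ketone F1. Corey–Chaykovsky methylenation (Me3S+ I−, KHMDS, THF, 0 °C) should give the 2,2-diaryloxirane F2. Meinwald rearrangement (ZnI2, toluene, rt) should give the 2,2-diarylacetaldehyde F3. Addition of 4-methoxyphenylmagnesium bromide (THF, −78 °C) should give the 1-(4-methoxyphenyl)-2,2-diarylethanol F4 as a mixture of isomers at the two new carbons. Treatment as in step 7 (TFA, pentamethylbenzene, CH2Cl2) should cleave all three benzyl-type ethers, ionise the 4-methoxybenzylic alcohol and let either of the two equivalent phenol oxygens of ring B close the trans dihydrofuran. This would give 18 together with the (2S,3S) diastereomer of the new ring F5; the two would be separated by preparative HPLC, and the route is rejoined at 18.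

Step 5. The aryllithium may deprotonate C3′ and open the dihydrofuran by β-elimination, the aryl Grignard may add incompletely to the electron-rich, doubly ortho-substituted nitrile, or the transimination may stall. The fallback replaces nitrile addition by aldehyde addition, oxidation and condensation. It sets out from 11, which is reduced (DIBAL-H, toluene, −78 °C; aqueous Rochelle salt) to 4-bromo-2,6-bis[(4-methoxybenzyl)oxy]benzaldehyde F6. The aryllithium 12 (from 9, n-BuLi, THF, −78 °C) should add to F6 within minutes at −78 °C, without transmetallation or heating, to give the diaryl carbinol F7. Dess–Martin periodinane (NaHCO3, CH2Cl2) should then give the diaryl ketone F1, the compound also met in the fallback for step 6. Condensation with anhydrous hydrazine (n-BuOH, 110 °C, sealed tube) returns to the route at hydrazone 15.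

Step 9. Protonation or bromoboration of the electron-rich stilbene by BBr3 and HBr may lead to oligomerisation before all six ethers are cleaved. The fallback removes the methyl groups before the alkene exists and brings the styrene in as its acetate. It sets out from 18, which is demethylated (BBr3, CH2Cl2, −78 °C → rt) to the heptaphenol bromide F8. Acetylation (Ac2O, pyridine, DMAP) should give the heptaacetate F9. Heck reaction with commercial 4-acetoxystyrene, CC(=O)Oc1ccc(C=C)cc1 (Pd(OAc)2, P(o-tol)3, Et3N, DMF, 90 °C), should give the E-stilbene octaacetate F10. Methanolysis (K2CO3, degassed MeOH, rt) returns to the route at the target 21.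

**Further compounds**

F1 | step 6 | [4-bromo-2,6-bis[(4-methoxybenzyl)oxy]phenyl][(2S,3R)-4-[(2,4-dimethoxybenzyl)oxy]-2-(2,4-dimethoxyphenyl)-3-(3,5-dimethoxyphenyl)-2,3-dihydrobenzofuran-6-yl]methanone | O=C(c1c(OCc2ccc(OC)cc2)cc(Br)cc1OCc1ccc(OC)cc1)c1cc(OCc2ccc(OC)cc2OC)c2c(c1)O[C@H](c1ccc(OC)cc1OC)[C@@H]2c1cc(OC)cc(OC)c1
F2 | step 6 | 2,2-diaryloxirane from F1 (both epimers at the oxirane carbon) | C1OC1(c1c(OCc2ccc(OC)cc2)cc(Br)cc1OCc1ccc(OC)cc1)c1cc(OCc2ccc(OC)cc2OC)c2c(c1)O[C@H](c1ccc(OC)cc1OC)[C@@H]2c1cc(OC)cc(OC)c1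
F3 | step 6 | 2,2-diarylacetaldehyde from F2 | O=CC(c1c(OCc2ccc(OC)cc2)cc(Br)cc1OCc1ccc(OC)cc1)c1cc(OCc2ccc(OC)cc2OC)c2c(c1)O[C@H](c1ccc(OC)cc1OC)[C@@H]2c1cc(OC)cc(OC)c1
F4 | step 6 | 1-(4-methoxyphenyl)-2,2-diarylethanol from F3 (mixture of isomers at the two new carbons) | COc1ccc(C(O)C(c2c(OCc3ccc(OC)cc3)cc(Br)cc2OCc2ccc(OC)cc2)c2cc(OCc3ccc(OC)cc3OC)c3c(c2)O[C@H](c2ccc(OC)cc2OC)[C@@H]3c2cc(OC)cc(OC)c2)cc1
F5 | step 6 | (2S,3S)-6-bromo-3-[(2R,3R)-2-(2,4-dimethoxyphenyl)-3-(3,5-dimethoxyphenyl)-4-hydroxy-2,3-dihydrobenzofuran-6-yl]-2-(4-methoxyphenyl)-2,3-dihydrobenzofuran-4-ol (diastereomer of 18) | Brc1cc(O)c2c(c1)O[C@H](c1ccc(OC)cc1)[C@H]2c1cc(O)c2c(c1)O[C@@H](c1ccc(OC)cc1OC)[C@@H]2c1cc(OC)cc(OC)c1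
F6 | step 5 | 4-bromo-2,6-bis[(4-methoxybenzyl)oxy]benzaldehyde | O=Cc1c(OCc2ccc(OC)cc2)cc(Br)cc1OCc1ccc(OC)cc1
F7 | step 5 | diaryl carbinol from 12 and F6 (both epimers at the carbinol carbon) | OC(c1c(OCc2ccc(OC)cc2)cc(Br)cc1OCc1ccc(OC)cc1)c1cc(OCc2ccc(OC)cc2OC)c2c(c1)O[C@H](c1ccc(OC)cc1OC)[C@@H]2c1cc(OC)cc(OC)c1
F8 | step 9 | (2R,3R)-6-bromo-3-[(2R,3R)-2-(2,4-dihydroxyphenyl)-3-(3,5-dihydroxyphenyl)-4-hydroxy-2,3-dihydrobenzofuran-6-yl]-2-(4-hydroxyphenyl)-2,3-dihydrobenzofuran-4-ol | Brc1cc(O)c2c(c1)O[C@@H](c1ccc(O)cc1)[C@@H]2c1cc(O)c2c(c1)O[C@@H](c1ccc(O)cc1O)[C@@H]2c1cc(O)cc(O)c1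
F9 | step 9 | heptaacetate of F8 | Brc1cc(OC(C)=O)c2c(c1)O[C@@H](c1ccc(OC(C)=O)cc1)[C@@H]2c1cc(OC(C)=O)c2c(c1)O[C@@H](c1ccc(OC(C)=O)cc1OC(C)=O)[C@@H]2c1cc(OC(C)=O)cc(OC(C)=O)c1
F10 | step 9 | octaacetate of the target | CC(=O)Oc1ccc(/C=C/c2cc(OC(C)=O)c3c(c2)O[C@@H](c2ccc(OC(C)=O)cc2)[C@@H]3c2cc(OC(C)=O)c3c(c2)O[C@@H](c2ccc(OC(C)=O)cc2OC(C)=O)[C@@H]3c2cc(OC(C)=O)cc(OC(C)=O)c2)cc1
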